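**Retrosynthetic overview**

1. Target ⇐ hydrogenolysis of five benzyl ethers ⇐ penta-O-benzyl acid ⇐ saponification of a cis-fused α-hydroxy-β-lactone (C-2 carboxyl tied to the C-3 oxygen) ⇐ enolate hydroxylation at C-2.
2. Key disconnection: β-lactone-fused tetralin ⇐ achiral keto-cinnamate (ring A carrying a phenyl acrylate arm and a CH2COCH2OBn arm) + 3,4,5-tris(benzyloxy)phenylboronic acid, by rhodium/chiral-diene aryl addition (C-1–aryl), enolate aldol onto the ketone (C-2–C-3) and lactonisation (O–CO) in one flask.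
3. Keto-cinnamate ⇐ 5-(benzyloxy)-2-bromo-4-methoxybenzaldehyde by Wittig olefination (CHO arm) and palladium-catalysed enol-ether arylation (Br arm).
4. Ring order: both benzene rings are bought; the cyclohexane ring of the tetralin and the four-membered lactone form together in the key step; the lactone is opened again two steps later.

Assumption 1: 1,2,3-tris(benzyloxy)-5-bromobenzene is taken as a purchasable catalogue compound (otherwise two routine steps, BBr3 then BnBr/K2CO3, from cheap 5-bromo-1,2,3-trimethoxybenzene).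
Assumption 2: (R,R)-Ph-bod* is taken to deliver the aryl group to the Re face of C-β of the cinnamate; the (S,S)-ligand is equally available and is used if a test run shows the opposite sense.

Tetralin numbering (C-1 aryl-bearing, C-2 carboxyl-bearing, C-3 hydroxymethyl-bearing, C-4 CH2) is used in the explanations.

**Step 1**
Reactants: 1 5-(benzyloxy)-2-bromo-4-methoxybenzaldehyde; 2 phenyl bromoacetate
Product: 5 phenyl (2E)-3-[5-(benzyloxy)-2-bromo-4-methoxyphenyl]prop-2-enoate, via phosphonium bromide 3 (not isolated), via ylide 4 (not isolated)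
Conditions: 2, PPh3, toluene, rt; then 1, Et3N, CH2Cl2, rt
Reagents that add atoms: none
Why: Wittig olefination with the ester-stabilised ylide made in the flask gives the (E)-cinnamate selectively, forms no stereocentre and leaves the aryl bromide, the benzyl ether and the phenyl ester untouched.

**Step 2**
Reactants: 6 1-(benzyloxy)propan-2-one
Product: 8 {[3-(benzyloxy)prop-1-en-2-yl]oxy}trimethylsilane, via lithium enolate 7 (not isolated)
Conditions: LiN(i-Pr)2 (commercial solution), THF, −78 °C; then Me3SiCl, −78 °C → rt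
Reagents that add atoms: chlorotrimethylsilane, C[Si](C)(C)Cl
Why: Kinetic enolisation of the α-alkoxy ketone at the methyl group (away from the alkoxy-bearing carbon) followed by O-silylation gives the terminal silyl enol ether; no stereocentre is formed.

**Step 3**
Reactants: 5 phenyl (2E)-3-[5-(benzyloxy)-2-bromo-4-methoxyphenyl]prop-2-enoate; 8 {[3-(benzyloxy)prop-1-en-2-yl]oxy}trimethylsilane
Product: 10 phenyl (2E)-3-{5-(benzyloxy)-2-[3-(benzyloxy)-2-oxopropyl]-4-methoxyphenyl}prop-2-enoate, via tin enolate 9 (not isolated)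
Conditions: PdCl2[P(o-tol)3]2 (3 mol %), Bu3SnF, toluene, 100 °C
Reagents that add atoms: none
Why: Kuwajima–Urabe palladium-catalysed α-arylation, in which Bu3SnF converts the silyl enol ether into a tin enolate that couples with the aryl bromide under neutral conditions, so the base-sensitive phenyl cinnamate survives and the aryl group is attached only to the former methyl carbon; no stereocentre is formed.

**Step 4**
Reactants: 11 1,2,3-tris(benzyloxy)-5-bromobenzene
Product: 14 [3,4,5-tris(benzyloxy)phenyl]boronic acid, via aryllithium 12 (not isolated), via lithium borate 13 (not isolated)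
Conditions: n-BuLi, THF, −78 °C; B(Oi-Pr)3, −78 °C → rt; then 1 M HCl
Reagents that add atoms: triisopropyl borate, CC(C)OB(OC(C)C)OC(C)C; water, O
Why: Bromine–lithium exchange, borylation and hydrolysis of the borate; benzyl ethers tolerate n-BuLi at −78 °C and no stereocentre is formed.

**Step 5**
Reactants: 10 phenyl (2E)-3-{5-(benzyloxy)-2-[3-(benzyloxy)-2-oxopropyl]-4-methoxyphenyl}prop-2-enoate; 14 [3,4,5-tris(benzyloxy)phenyl]boronic acid
Product: 17 (2aR,3S,8aS)-5-(benzyloxy)-8a-[(benzyloxy)methyl]-6-methoxy-3-[3,4,5-tris(benzyloxy)phenyl]-2a,3,8,8a-tetrahydro-2H-naphtho[2,3-b]oxet-2-one, via rhodium enolate 15 (not isolated), via aldolate 16 (not isolated)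
Conditions: [RhCl(C2H4)2]2 (2.5 mol %), (R,R)-Ph-bod* [(1R,4R)-2,5-diphenylbicyclo[2.2.2]octa-2,5-diene] (5.5 mol %), 14 (2 equiv), K3PO4 (0.5 equiv), dry 1,4-dioxane, 40 °C
Reagents that add atoms: none
Why: Proposed new method: the aryl–rhodium species formed by transmetalation of 14 adds to the Re face of C-β of the cinnamate under ligand control (Hayashi–Miyaura asymmetric 1,4-addition, sets C-1), the resulting rhodium enolate closes the six-membered ring by aldol addition to the tethered α-benzyloxy ketone with the C-1 hydrogen eclipsing the enolate (allylic 1,3-strain puts the new aryl group trans to the acyl group, sets C-2), and only the aldolate whose oxygen is cis to the phenyl ester can expel phenoxide to give the β-lactone while the trans aldolate reverts by retro-aldol (sets C-3) and the released Rh–OPh re-enters transmetalation; the closest known reactions are the rhodium-catalysed tandem conjugate addition–aldol cyclisation of enone-ketones (Krische type) and the aldol–lactonisation of phenyl and thiophenyl ester enolates with ketones (Danheiser type).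

**Step 6**
Reactants: 17 (2aR,3S,8aS)-5-(benzyloxy)-8a-[(benzyloxy)methyl]-6-methoxy-3-[3,4,5-tris(benzyloxy)phenyl]-2a,3,8,8a-tetrahydro-2H-naphtho[2,3-b]oxet-2-one
Product: 19 (2aS,3S,8aR)-5-(benzyloxy)-8a-[(benzyloxy)methyl]-2a-hydroxy-6-methoxy-3-[3,4,5-tris(benzyloxy)phenyl]-2a,3,8,8a-tetrahydro-2H-naphtho[2,3-b]oxet-2-one, via lactone enolate 18 (not isolated)
Conditions: LiN(i-Pr)2, THF, −78 °C; 2-(benzenesulfonyl)-3-phenyloxaziridine, −78 °C; AcOH quench
Reagents that add atoms: 2-(benzenesulfonyl)-3-phenyloxaziridine, O=S(=O)(c1ccccc1)N1OC1c1ccccc1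
Why: Davis enolate hydroxylation of the β-lactone enolate, in which oxygen can only enter on the face that keeps the four-membered ring cis-fused, so OH replaces the C-2 hydrogen with retention (cis to the aryl group and to CH2OBn, trans to the C-3 oxygen).

**Step 7**
Reactants: 19 (2aS,3S,8aR)-5-(benzyloxy)-8a-[(benzyloxy)methyl]-2a-hydroxy-6-methoxy-3-[3,4,5-tris(benzyloxy)phenyl]-2a,3,8,8a-tetrahydro-2H-naphtho[2,3-b]oxet-2-one
Product: 21 (1S,2S,3R)-7-(benzyloxy)-3-[(benzyloxy)methyl]-2,3-dihydroxy-6-methoxy-1-[3,4,5-tris(benzyloxy)phenyl]-1,2,3,4-tetrahydronaphthalene-2-carboxylic acid, via lithium carboxylate 20 (not isolated)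
Conditions: LiOH, THF/H2O, 0 °C → rt; then 1 M HCl to pH 3
Reagents that add atoms: lithium hydroxide, [Li+].[OH-]
Why: Saponification by acyl–oxygen cleavage of the strained β-lactone leaves the C-3–O bond and all three stereocentres untouched and releases the acid and the tertiary alcohol, while the benzyl ether on the CH2O group blocks any γ-lactone formation.

**Step 8**
Reactants: 21 (1S,2S,3R)-7-(benzyloxy)-3-[(benzyloxy)methyl]-2,3-dihydroxy-6-methoxy-1-[3,4,5-tris(benzyloxy)phenyl]-1,2,3,4-tetrahydronaphthalene-2-carboxylic acid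
Product: 22 (1S,2S,3R)-2,3,7-trihydroxy-3-(hydroxymethyl)-6-methoxy-1-(3,4,5-trihydroxyphenyl)-1,2,3,4-tetrahydronaphthalene-2-carboxylic acid
Conditions: H2 (1 atm), 10% Pd/C, THF/MeOH, rt, then filtration under argon
Reagents that add atoms: none
Why: Catalytic hydrogenolysis removes the five benzyl ethers under neutral conditions that leave the aryl methyl ether, the tertiary alcohols, the acid and the doubly benzylic C-1–H untouched, so no stereocentre is affected.

**Compound list**

The descriptor changes between 17 and 19 (2aR→2aS, 8aS→8aR) are CIP priority effects only; the geometry is retained.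

1 | 5-(benzyloxy)-2-bromo-4-methoxybenzaldehyde | COc1cc(Br)c(C=O)cc1OCc1ccccc1 | starting material
2 | phenyl bromoacetate | BrCC(=O)Oc1ccccc1 | starting material
3 | (2-oxo-2-phenoxyethyl)triphenylphosphonium bromide | O=C(C[P+](c1ccccc1)(c1ccccc1)c1ccccc1)Oc1ccccc1.[Br-] | intermediate
4 | phenyl (triphenylphosphoranylidene)acetate | O=C(C=P(c1ccccc1)(c1ccccc1)c1ccccc1)Oc1ccccc1 | intermediate
5 | phenyl (2E)-3-[5-(benzyloxy)-2-bromo-4-methoxyphenyl]prop-2-enoate | COc1cc(Br)c(/C=C/C(=O)Oc2ccccc2)cc1OCc1ccccc1 | intermediate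
6 | 1-(benzyloxy)propan-2-one | CC(=O)COCc1ccccc1 | starting material
7 | lithium 3-(benzyloxy)prop-1-en-2-olate | [Li+].[O-]C(=C)COCc1ccccc1 | intermediate
8 | {[3-(benzyloxy)prop-1-en-2-yl]oxy}trimethylsilane | C=C(O[Si](C)(C)C)COCc1ccccc1 | intermediate
9 | {[3-(benzyloxy)prop-1-en-2-yl]oxy}tributylstannane | C=C(O[Sn](CCCC)(CCCC)CCCC)COCc1ccccc1 | intermediate
10 | phenyl (2E)-3-{5-(benzyloxy)-2-[3-(benzyloxy)-2-oxopropyl]-4-methoxyphenyl}prop-2-enoate | COc1cc(CC(=O)COCc2ccccc2)c(/C=C/C(=O)Oc2ccccc2)cc1OCc1ccccc1 | intermediate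
11 | 1,2,3-tris(benzyloxy)-5-bromobenzene | Brc1cc(OCc2ccccc2)c(OCc2ccccc2)c(OCc2ccccc2)c1 | starting material
12 | [3,4,5-tris(benzyloxy)phenyl]lithium | [Li]c1cc(OCc2ccccc2)c(OCc2ccccc2)c(OCc2ccccc2)c1 | intermediate
13 | lithium triisopropoxy[3,4,5-tris(benzyloxy)phenyl]borate | [Li+].CC(C)O[B-](OC(C)C)(OC(C)C)c1cc(OCc2ccccc2)c(OCc2ccccc2)c(OCc2ccccc2)c1 | intermediate
14 | [3,4,5-tris(benzyloxy)phenyl]boronic acid | OB(O)c1cc(OCc2ccccc2)c(OCc2ccccc2)c(OCc2ccccc2)c1 | intermediate
15 | rhodium-bound enolate of phenyl (3S)-3-{5-(benzyloxy)-2-[3-(benzyloxy)-2-oxopropyl]-4-methoxyphenyl}-3-[3,4,5-tris(benzyloxy)phenyl]propanoate (drawn as the enolate anion) | COc1cc(CC(=O)COCc2ccccc2)c(cc1OCc1ccccc1)[C@H](c1cc(OCc2ccccc2)c(OCc2ccccc2)c(OCc2ccccc2)c1)C=C([O-])Oc1ccccc1 | intermediate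
16 | phenyl (1S,2R,3S)-7-(benzyloxy)-3-[(benzyloxy)methyl]-6-methoxy-3-oxido-1-[3,4,5-tris(benzyloxy)phenyl]-1,2,3,4-tetrahydronaphthalene-2-carboxylate, drawn as the potassium alkoxide (C-3 oxygen cis to the C-2 ester, aryl trans to the ester) | COc1cc2c(cc1OCc3ccccc3)[C@H](c3cc(OCc4ccccc4)c(OCc4ccccc4)c(OCc4ccccc4)c3)[C@@H](C(=O)Oc3ccccc3)[C@]([O-])(COCc3ccccc3)C2.[K+] | intermediate
17 | (2aR,3S,8aS)-5-(benzyloxy)-8a-[(benzyloxy)methyl]-6-methoxy-3-[3,4,5-tris(benzyloxy)phenyl]-2a,3,8,8a-tetrahydro-2H-naphtho[2,3-b]oxet-2-one (cis-fused β-lactone, aryl trans to the lactone carbonyl) | COc1cc2c(cc1OCc3ccccc3)[C@H](c3cc(OCc4ccccc4)c(OCc4ccccc4)c(OCc4ccccc4)c3)[C@@H](C(=O)O5)[C@]5(COCc3ccccc3)C2 | intermediate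
18 | lithium (3S,8aS)-5-(benzyloxy)-8a-[(benzyloxy)methyl]-6-methoxy-3-[3,4,5-tris(benzyloxy)phenyl]-3,8-dihydro-8aH-naphtho[2,3-b]oxet-2-olate | COc1cc2c(cc1OCc3ccccc3)[C@H](c3cc(OCc4ccccc4)c(OCc4ccccc4)c(OCc4ccccc4)c3)C5=C([O-])O[C@@]5(COCc3ccccc3)C2.[Li+] | intermediate
19 | (2aS,3S,8aR)-5-(benzyloxy)-8a-[(benzyloxy)methyl]-2a-hydroxy-6-methoxy-3-[3,4,5-tris(benzyloxy)phenyl]-2a,3,8,8a-tetrahydro-2H-naphtho[2,3-b]oxet-2-one | COc1cc2c(cc1OCc3ccccc3)[C@H](c3cc(OCc4ccccc4)c(OCc4ccccc4)c(OCc4ccccc4)c3)[C@@](O)(C(=O)O5)[C@]5(COCc3ccccc3)C2 | intermediate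
20 | lithium (1S,2S,3R)-7-(benzyloxy)-3-[(benzyloxy)methyl]-2,3-dihydroxy-6-methoxy-1-[3,4,5-tris(benzyloxy)phenyl]-1,2,3,4-tetrahydronaphthalene-2-carboxylate | COc1cc2c(cc1OCc3ccccc3)[C@H](c3cc(OCc4ccccc4)c(OCc4ccccc4)c(OCc4ccccc4)c3)[C@@](O)(C(=O)[O-])[C@](O)(COCc3ccccc3)C2.[Li+] | intermediate
21 | (1S,2S,3R)-7-(benzyloxy)-3-[(benzyloxy)methyl]-2,3-dihydroxy-6-methoxy-1-[3,4,5-tris(benzyloxy)phenyl]-1,2,3,4-tetrahydronaphthalene-2-carboxylic acid | COc1cc2c(cc1OCc3ccccc3)[C@H](c3cc(OCc4ccccc4)c(OCc4ccccc4)c(OCc4ccccc4)c3)[C@@](O)(C(=O)O)[C@](O)(COCc3ccccc3)C2 | intermediate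
22 | (1S,2S,3R)-2,3,7-trihydroxy-3-(hydroxymethyl)-6-methoxy-1-(3,4,5-trihydroxyphenyl)-1,2,3,4-tetrahydronaphthalene-2-carboxylic acid | COc1cc2c(cc1O)[C@H](c1cc(O)c(O)c(O)c1)[C@@](O)(C(=O)O)[C@](O)(CO)C2 | target

**Step count and risks**

Total steps: 8. Longest linear sequence: 6 (1 → 5 → 10 → 17 → 19 → 21 → 22).

Most likely to fail, first: step 5. The rhodium enolate may be protonated before the aldol, the aldolate may not lactonise, base may trigger Michael closure of the ketone's CH(OBn) carbon onto the cinnamate, and the sense of induction needs checking. Fallback, from 10 back to 17: run only the rhodium/(R,R)-Ph-bod* conjugate addition of 14 under protic conditions (aq. KOH, dioxane/H2O), which gives after protonation the open-chain phenyl (3S)-3-{5-(benzyloxy)-2-[3-(benzyloxy)-2-oxopropyl]-4-methoxyphenyl}-3-[3,4,5-tris(benzyloxy)phenyl]propanoate F1. Cleave the phenyl ester with LiOH/H2O2 to the keto acid (3S)-3-{5-(benzyloxy)-2-[3-(benzyloxy)-2-oxopropyl]-4-methoxyphenyl}-3-[3,4,5-tris(benzyloxy)phenyl]propanoic acid F2. Then close both rings by a nucleophile-catalysed aldol-lactonisation of Romo type (2-bromo-1-propylpyridinium triflate, 4-pyrrolidinopyridine, i-Pr2NEt, CH2Cl2), whose acylammonium enolate forms only at the acid side and obeys the same allylic-strain model, to rejoin the route at 17.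

Second: step 6. The ring-fusion hydrogen is flanked by the cis aryl and CH2OBn groups, and the β-lactone enolate may decompose.

Third: step 3. The silyl enol ether 8 may not be regiochemically pure, the hindered electron-rich bromide may couple slowly, and 10 is base-sensitive. Fallback, from 5 back to 10: nickel-catalysed reductive cross-electrophile coupling of 5 with benzyl glycidyl ether (NiBr2·dme, 2,2'-bipyridine, NaI, Mn powder, DMPU), opening the epoxide at its terminal carbon, gives the alcohol phenyl (2E)-3-{5-(benzyloxy)-2-[3-(benzyloxy)-2-hydroxypropyl]-4-methoxyphenyl}prop-2-enoate F3 (racemic carbinol, stereocentre removed next). Dess–Martin oxidation in CH2Cl2 then gives 10.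

**Further compounds**

F1 | step 5 | phenyl (3S)-3-{5-(benzyloxy)-2-[3-(benzyloxy)-2-oxopropyl]-4-methoxyphenyl}-3-[3,4,5-tris(benzyloxy)phenyl]propanoate | COc1cc(CC(=O)COCc2ccccc2)c(cc1OCc1ccccc1)[C@H](c1cc(OCc2ccccc2)c(OCc2ccccc2)c(OCc2ccccc2)c1)CC(=O)Oc1ccccc1
F2 | step 5 | (3S)-3-{5-(benzyloxy)-2-[3-(benzyloxy)-2-oxopropyl]-4-methoxyphenyl}-3-[3,4,5-tris(benzyloxy)phenyl]propanoic acid | COc1cc(CC(=O)COCc2ccccc2)c(cc1OCc1ccccc1)[C@H](c1cc(OCc2ccccc2)c(OCc2ccccc2)c(OCc2ccccc2)c1)CC(=O)O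
F3 | step 3 | phenyl (2E)-3-{5-(benzyloxy)-2-[3-(benzyloxy)-2-hydroxypropyl]-4-methoxyphenyl}prop-2-enoate | COc1cc(CC(O)COCc2ccccc2)c(/C=C/C(=O)Oc2ccccc2)cc1OCc1ccccc1
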